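36.5% of the charge is the target level I read in the delta run from 0.333 min to 2.50 min, yet its protic impurity is 11.4% of the starting material. I must choose how dry the next charge has to be.

| flask | starting material | protic impurity | remark | time |
|---|---|---|---|---|
| delta | 5 mM | 0.57 mM | run made earlier |  |
| epsilon | 5 mM | 9.4 mM | run made earlier |  |
| Thursday's | 5.0 mM | 0.500 mM |  | 2.5 min |
| Sunday's | 5.0 mM | 1.00 mM |  | 2.5 min |
| Friday's | 5.0 mM | 2.00 mM |  | 2.5 min |
| Saturday's | 5.0 mM | 4.00 mM |  | 2.5 min |
| Wednesday's | 5.0 mM | 8.00 mM |  | 2.5 min |

| delta: time / min | delta: target / % | epsilon: time / min | epsilon: target / % |
|---|---|---|---|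
| 0.200 | 26 | 0.167 | 2 |
| 0.333 | 37 | 0.417 | 2 |
| 0.500 | 36 | 0.667 | 0 |
| 0.667 | 35 | 1.00 | 1 |
| 1.00 | 35 | 1.50 | 0 |
| 1.50 | 37 | 2.00 | 0 |
| 2.50 | 39 | 2.50 | 3 |

(readings scatter by 2 percentage points)

- the analysis behind the earlier runs scatters by 2 percentage points, standard deviation
- "hardly changes" means that all values lie within two and a half points (for a concentration: within two and a half percent of the largest)

- amount of target at the end, in percent of the starting material charged for Thursday's, Sunday's, Friday's, Saturday's, Wednesday's, in this order
- how that number moves from the first to the last of them (rises, then falls / falls all the way / hardly changes / rises all the way / falls, then rises)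

1. I assume that each protic impurity consumes one starting material. The epsilon run has more impurity than starting material and reads 3% at 2.50 min, against a scatter of 2 percentage points. That fits my assumption.

2. In the delta run, target and impurity's share leave 52.1% of the charge unaccounted for. I take this as starting material still present, in a reversible step that gives target and by-product one for one.

3. My budget is the starting material charged minus the protic impurity charged. The plateau quotient, c(target) × c(by-product) / c(starting material), is an equilibrium constant as read from one run. In the delta run c(target) reads 1.83 mM, so the quotient Q reads 1.28 mM.

4. Solving for c(target) with each budget, I get 36.9% for Thursday's flask, 34.2% for Sunday's, 28.4% for Friday's and 13.2% for Saturday's. Wednesday's charge has more impurity than starting material, so I expect it to read near the epsilon run.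

5. The forecast gives 40%, 23%, 11%, 5% and 2%, and says the row falls all the way. It has the impurity “act repeatedly, as a catalyst for a competing path”, and there my reckoning differs from it.

6. Friday's charge separates us by 17 points, more than Sunday's or Saturday's. I run that level next. By my reckoning, drying it down to Thursday's level buys 8.5 points.

    starting material ⇌ target + by-product (K = 0.00145 M, k = 0.0412 s⁻¹)
    starting material + protic impurity → quenched substrate (k = 779 M⁻¹ s⁻¹)

The flasks end at 38.6%, 35.8%, 29.7%, 13.6% and 0.841%, so the row falls all the way. Saturday's flask at 2.50 min holds quenched substrate at 80.0% of the charge, protic impurity at 0% of its own charge, and by-product at 0.681 mM. I put Q to use on Saturday's flask: its target is 0.680 mM, and that concentration multiplied by itself and divided by Q asks for 7.23% of the charge as starting material, while Saturday's flask holds 6.39%.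

All runs are calculated from invented constants, and the scatter is random.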